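**Retrosynthetic overview**
- The target is reached by a late cis-selective Shi epoxidation of the C1=C2 bond of the ring diene, after acylation of the C8 hydroxyl with the 2-(hydroxymethyl)acrylate unit.
- The 13-acetoxy butenolide (C6–O lactone bond, C12 from CO, C13–OAc) comes in one step from a macrocyclic α-allenol by a new oxidative acetoxy-cyclocarbonylation; this is the key C–O bond-forming step.
- The 10-membered carbocycle and the allenol come from a chromium-mediated intramolecular SE2′ propargylation of a 4,5-epoxy aldehyde (C6–C7).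
- The open-chain precursor comes from an asymmetric allylboration (C8–C9, sets C8) of 4-chlorobut-2-ynal with an allylboronate carrying the (Z)-diene and the Sharpless epoxide (C4, C5).
- Ring order: 4,5-oxirane, then the 10-membered carbocycle, then the butenolide, then the 1,2-oxirane.

Assumption: locants C1–C15 follow germacrane numbering of the target (ring C1–C10; C11–C13 on C7 with C12 the lactone carbonyl; C14 on C10; C15 on C4), which makes the target (1R,2S,4R,5R,6S,8S).

Step 1
Reactants: 1 ethynyltrimethylsilane; 2 3-bromoprop-1-yne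
Product: 4 trimethyl(penta-1,4-diyn-1-yl)silane, via alkynylmagnesium bromide 3 (not isolated)
Conditions: EtMgBr, THF, 0 °C to rt; then 2, CuCl (5 mol%), 50 °C
Reagents that add atoms: none
Why: Copper-catalysed SN2 coupling of an alkynyl Grignard reagent with propargyl bromide gives the skipped diyne, the silyl group blocking one alkyne terminus.

Step 2
Reactants: 4 trimethyl(penta-1,4-diyn-1-yl)silane
Product: 7 (2E)-3-methyl-6-(trimethylsilyl)hex-2-en-5-yn-1-ol, via alkenylalane 5 (not isolated), via lithium alkenylalanate 6 (not isolated)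
Conditions: Me3Al, Cp2ZrCl2 (20 mol%), CH2Cl2, rt; then n-BuLi, THF, −78 °C; then (CH2O)n, rt
Reagents that add atoms: trimethylaluminium C[Al](C)C; paraformaldehyde (formaldehyde) C=O
Why: Negishi zirconium-catalysed syn-carboalumination of the terminal alkyne (methyl to the internal carbon) followed by hydroxymethylation of the alanate fixes the E trisubstituted C4=C5 alkene, the silylalkyne being inert.

Step 3
Reactants: 7 (2E)-3-methyl-6-(trimethylsilyl)hex-2-en-5-yn-1-ol
Product: 8 [(2R,3R)-3-methyl-3-[3-(trimethylsilyl)prop-2-yn-1-yl]oxiran-2-yl]methanol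
Conditions: Ti(OiPr)4 (10 mol%), D-(−)-diethyl tartrate (12 mol%), t-BuOOH, 4 Å MS, CH2Cl2, −20 °C
Reagents that add atoms: tert-butyl hydroperoxide CC(C)(C)OO
Why: Sharpless asymmetric epoxidation sets C4 and C5; D-(−)-tartrate gives the (2R,3R) epoxy alcohol, the antipode of the (2S,3S) series that L-(+)-tartrate gives with geraniol-type alcohols.

Step 4
Reactants: 8 [(2R,3R)-3-methyl-3-[3-(trimethylsilyl)prop-2-yn-1-yl]oxiran-2-yl]methanol; 9 2-bromoprop-2-en-1-ol
Product: 11 [(2R,3R)-3-[4-(hydroxymethyl)pent-4-en-2-yn-1-yl]-3-methyloxiran-2-yl]methanol, via terminal alkyne 10 (not isolated)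
Conditions: K2CO3 (cat.), MeOH, rt; concentrate; then 9, Pd(PPh3)4 (5 mol%), CuI (10 mol%), Et3N, THF, 40 °C
Reagents that add atoms: none
Why: Protodesilylation followed by Sonogashira coupling with the vinyl bromide builds the C10(=C14)–C1≡C2 enyne and tolerates the epoxy alcohol.

Step 5
Reactants: 11 [(2R,3R)-3-[4-(hydroxymethyl)pent-4-en-2-yn-1-yl]-3-methyloxiran-2-yl]methanol
Product: 12 [(2R,3R)-3-[(2Z)-4-(hydroxymethyl)penta-2,4-dien-1-yl]-3-methyloxiran-2-yl]methanol
Conditions: Zn dust activated with Cu(OAc)2 and AgNO3, MeOH/H2O (1:1), 40 °C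
Reagents that add atoms: none
Why: Boland reduction semi-reduces only the conjugated alkyne, cis-selectively and without over-reduction, giving the (Z)-C1=C2 alkene needed for the cis-epoxide.

Step 6
Reactants: 12 [(2R,3R)-3-[(2Z)-4-(hydroxymethyl)penta-2,4-dien-1-yl]-3-methyloxiran-2-yl]methanol
Product: 13 [(2R,3R)-3-methyl-3-[(2Z)-4-[(4,4,5,5-tetramethyl-1,3,2-dioxaborolan-2-yl)methyl]penta-2,4-dien-1-yl]oxiran-2-yl]methanol
Conditions: B2pin2, [Pd(MeCN)4](BF4)2 (2 mol%), DMSO, rt
Reagents that add atoms: bis(pinacolato)diboron CC1(C)OB(OC1(C)C)B1OC(C)(C)C(C)(C)O1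
Why: Palladium-catalysed allylic C–OH borylation through a π-allyl intermediate ionises only the allylic alcohol, leaving the epoxy alcohol untouched, and the symmetric 2-substituted allyl unit can give only one boronate.

Step 7
Reactants: 14 4-chlorobut-2-yn-1-ol
Product: 15 4-chlorobut-2-ynal
Conditions: MnO2, CH2Cl2, rt; filtered solution used directly
Reagents that add atoms: none
Why: Manganese dioxide oxidation of a propargylic alcohol gives the sensitive ynal without touching the propargylic chloride.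

Step 8
Reactants: 13 [(2R,3R)-3-methyl-3-[(2Z)-4-[(4,4,5,5-tetramethyl-1,3,2-dioxaborolan-2-yl)methyl]penta-2,4-dien-1-yl]oxiran-2-yl]methanol; 15 4-chlorobut-2-ynal
Product: 16 [(2R,3R)-3-[(2Z,6S)-9-chloro-6-hydroxy-4-methylidenenon-2-en-7-yn-1-yl]-3-methyloxiran-2-yl]methanol
Conditions: (S)-TRIP phosphoric acid (5 mol%), 4 Å MS, toluene, −30 °C; aq. NaHCO3 work-up
Reagents that add atoms: none
Why: Chiral phosphoric acid-catalysed allylboration through a chair transition state forms C8–C9 and sets C8 as S by Si-face addition; (S)-TRIP is chosen by analogy with (R)-TRIP giving R carbinols from aryl aldehydes, so the catalyst hand should be confirmed on a model.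

Step 9
Reactants: 16 [(2R,3R)-3-[(2Z,6S)-9-chloro-6-hydroxy-4-methylidenenon-2-en-7-yn-1-yl]-3-methyloxiran-2-yl]methanol
Product: 17 (2S,3R)-3-[(2Z,6S)-9-chloro-6-hydroxy-4-methylidenenon-2-en-7-yn-1-yl]-3-methyloxirane-2-carbaldehyde
Conditions: TEMPO (10 mol%), PhI(OAc)2, CH2Cl2, rt
Reagents that add atoms: none
Why: Oxoammonium (TEMPO) oxidation is selective for the primary alcohol over the secondary propargylic one and gives the epoxy aldehyde under neutral conditions.

Step 10
Reactants: 17 (2S,3R)-3-[(2Z,6S)-9-chloro-6-hydroxy-4-methylidenenon-2-en-7-yn-1-yl]-3-methyloxirane-2-carbaldehyde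
Product: 18 (2S,3R)-3-[(2Z,6S)-6-[(tert-butyldimethylsilyl)oxy]-9-chloro-4-methylidenenon-2-en-7-yn-1-yl]-3-methyloxirane-2-carbaldehyde
Conditions: TBSCl, imidazole, CH2Cl2, 0 °C to rt
Reagents that add atoms: tert-butyldimethylsilyl chloride CC(C)(C)[Si](C)(C)Cl
Why: Silylation turns the C8 oxygen into a poor leaving group and a non-nucleophile, so it neither eliminates from the organochromium in step 11 nor competes for lactonisation in step 12.

Step 11
Reactants: 18 (2S,3R)-3-[(2Z,6S)-6-[(tert-butyldimethylsilyl)oxy]-9-chloro-4-methylidenenon-2-en-7-yn-1-yl]-3-methyloxirane-2-carbaldehyde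
Product: 19 (1Z,4R,5R,6S,8S)-8-[(tert-butyldimethylsilyl)oxy]-4,5-epoxy-7-ethenylidene-4-methyl-10-methylidenecyclodec-1-en-6-ol
Conditions: CrCl2 (6 equiv), LiI (20 mol%), THF, slow addition to 2 mM, rt
Reagents that add atoms: none
Why: Intramolecular Nozaki–Hiyama (Barbier) propargylation: the γ-substituted propargylchromium adds SE2′ through C7, closing the 10-membered ring with an exocyclic allene, and chelation of chromium by the aldehyde and epoxide oxygens is expected to give the 5,6-threo (6S) alcohol, as in chromium closures of 4,5-epoxygermacranolide precursors.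

Step 12
Reactants: 19 (1Z,4R,5R,6S,8S)-8-[(tert-butyldimethylsilyl)oxy]-4,5-epoxy-7-ethenylidene-4-methyl-10-methylidenecyclodec-1-en-6-ol
Product: 20 (1Z,4R,5R,6S,8S)-13-acetoxy-8-[(tert-butyldimethylsilyl)oxy]-4,5-epoxygermacra-1,7(11),10(14)-trien-12,6-olide
Conditions: Pd(OAc)2 (10 mol%), 1,4-benzoquinone (1.5 equiv), LiOAc (2 equiv), CO (1 atm), 4 Å MS, THF, 0 °C to rt
Reagents that add atoms: carbon monoxide [C-]#[O+]; lithium acetate [Li+].CC(=O)[O-]
Why: Proposed new method: divalent palladium, CO and the C6 hydroxyl form an alkoxycarbonyl–palladium species (as in oxidative carbonylation of alcohols) that inserts the adjacent allene with acyl transfer to the central carbon C11, closing the five-membered lactone and leaving a π-allyl complex (C7–C11–C13) which acetate attacks at the unhindered terminus C13 to give the conjugated tetrasubstituted butenolide, while benzoquinone reoxidises zerovalent palladium and C6 keeps its configuration because its C–O bond is never broken; the closest known reaction types are the palladium-catalysed alkoxy-alkoxycarbonylation of allenes, the ruthenium-catalysed cyclocarbonylation of allenyl alcohols and acetate capture of π-allyl intermediates in palladium/benzoquinone diene oxidations.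

Step 13
Reactants: 20 (1Z,4R,5R,6S,8S)-13-acetoxy-8-[(tert-butyldimethylsilyl)oxy]-4,5-epoxygermacra-1,7(11),10(14)-trien-12,6-olide
Product: 21 (1Z,4R,5R,6S,8S)-13-acetoxy-4,5-epoxy-8-hydroxygermacra-1,7(11),10(14)-trien-12,6-olide
Conditions: Bu4NF/AcOH (1:1), THF, 0 °C to rt
Reagents that add atoms: none
Why: Buffered fluoride desilylation frees the C8 alcohol without base-induced loss or migration of the allylic 13-acetate and without acid-induced transannular opening of the epoxide.

Step 14
Reactants: 22 ethyl 2-(hydroxymethyl)prop-2-enoate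
Product: 24 2-({[tert-butyl(dimethyl)silyl]oxy}methyl)prop-2-enoic acid, via silyl ether ester 23 (not isolated)
Conditions: TBSCl, imidazole, CH2Cl2, rt; then LiOH, THF/H2O, 0 °C; 1 M HCl to pH 4
Reagents that add atoms: tert-butyldimethylsilyl chloride CC(C)(C)[Si](C)(C)Cl; lithium hydroxide [Li+].[OH-]
Why: Silylation then saponification gives the side-chain acid with its primary hydroxyl masked, so that it cannot self-esterify in step 15.

Step 15
Reactants: 21 (1Z,4R,5R,6S,8S)-13-acetoxy-4,5-epoxy-8-hydroxygermacra-1,7(11),10(14)-trien-12,6-olide; 24 2-({[tert-butyl(dimethyl)silyl]oxy}methyl)prop-2-enoic acid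
Product: 25 (1Z,4R,5R,6S,8S)-13-acetoxy-8-{[2-({[tert-butyl(dimethyl)silyl]oxy}methyl)prop-2-enoyl]oxy}-4,5-epoxygermacra-1,7(11),10(14)-trien-12,6-olide
Conditions: DCC, DMAP (10 mol%), CH2Cl2, 0 °C
Reagents that add atoms: none
Why: Steglich esterification forms the C8–O ester bond with retention at C8 under near-neutral conditions.

Step 16
Reactants: 25 (1Z,4R,5R,6S,8S)-13-acetoxy-8-{[2-({[tert-butyl(dimethyl)silyl]oxy}methyl)prop-2-enoyl]oxy}-4,5-epoxygermacra-1,7(11),10(14)-trien-12,6-olide
Product: 26 (1Z,4R,5R,6S,8S)-13-acetoxy-4,5-epoxy-8-{[2-(hydroxymethyl)prop-2-enoyl]oxy}germacra-1,7(11),10(14)-trien-12,6-olide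
Conditions: Bu4NF/AcOH (1:1), THF, 0 °C
Reagents that add atoms: none
Why: Buffered fluoride desilylation of the primary silyl ether is done before the acid- and nucleophile-sensitive vinyl epoxide is introduced.

Step 17
Reactants: 26 (1Z,4R,5R,6S,8S)-13-acetoxy-4,5-epoxy-8-{[2-(hydroxymethyl)prop-2-enoyl]oxy}germacra-1,7(11),10(14)-trien-12,6-olide
Product: 27 (1R,2S,4R,5R,6S,8S)-13-acetoxy-1,2:4,5-diepoxy-8-{[2-(hydroxymethyl)prop-2-enoyl]oxy}germacra-7(11),10(14)-dien-12,6-olide (CNP0233746.1)
Conditions: Shi D-glucose-derived N-(4-tolyl)oxazolidinone ketone (30 mol%), Oxone (2KHSO5·KHSO4·K2SO4), K2CO3/AcOH buffer (pH 8), Bu4NHSO4, DME/dimethoxymethane, −10 °C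
Reagents that add atoms: potassium peroxymonosulfate [K+].[O-]S(=O)(=O)OO
Why: Shi asymmetric epoxidation with the oxazolidinone ketone epoxidises the cis alkene of a conjugated diene stereospecifically through a spiro transition state with the vinyl group next to the oxazolidinone, expected to give the (1R,2S) vinyl cis-epoxide by analogy with cis-β-methylstyrene, while the 1,1-disubstituted and electron-poor alkenes are left alone.

**Compound list**
1 | ethynyltrimethylsilane | C[Si](C)(C)C#C | starting material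
2 | 3-bromoprop-1-yne | BrCC#C | starting material
3 | bromo[(trimethylsilyl)ethynyl]magnesium | C[Si](C)(C)C#C[Mg]Br | intermediate
4 | trimethyl(penta-1,4-diyn-1-yl)silane | C[Si](C)(C)C#CCC#C | intermediate
5 | dimethyl[(1E)-2-methyl-5-(trimethylsilyl)pent-1-en-4-yn-1-yl]alane | C[Al](C)/C=C(\C)CC#C[Si](C)(C)C | intermediate
6 | lithium butyldimethyl[(1E)-2-methyl-5-(trimethylsilyl)pent-1-en-4-yn-1-yl]alanate | [Li+].CCCC[Al-](C)(C)/C=C(\C)CC#C[Si](C)(C)C | intermediate
7 | (2E)-3-methyl-6-(trimethylsilyl)hex-2-en-5-yn-1-ol | C[Si](C)(C)C#CC/C(C)=C/CO | intermediate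
8 | [(2R,3R)-3-methyl-3-[3-(trimethylsilyl)prop-2-yn-1-yl]oxiran-2-yl]methanol | C[Si](C)(C)C#CC[C@@]1(C)O[C@@H]1CO | intermediate
9 | 2-bromoprop-2-en-1-ol | OCC(Br)=C | starting material
10 | [(2R,3R)-3-methyl-3-(prop-2-yn-1-yl)oxiran-2-yl]methanol | C#CC[C@@]1(C)O[C@@H]1CO | intermediate
11 | [(2R,3R)-3-[4-(hydroxymethyl)pent-4-en-2-yn-1-yl]-3-methyloxiran-2-yl]methanol | OCC(=C)C#CC[C@@]1(C)O[C@@H]1CO | intermediate
12 | [(2R,3R)-3-[(2Z)-4-(hydroxymethyl)penta-2,4-dien-1-yl]-3-methyloxiran-2-yl]methanol | OCC(=C)/C=C\C[C@@]1(C)O[C@@H]1CO | intermediate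
13 | [(2R,3R)-3-methyl-3-[(2Z)-4-[(4,4,5,5-tetramethyl-1,3,2-dioxaborolan-2-yl)methyl]penta-2,4-dien-1-yl]oxiran-2-yl]methanol | CC1(C)OB(CC(=C)/C=C\C[C@@]2(C)O[C@@H]2CO)OC1(C)C | intermediate
14 | 4-chlorobut-2-yn-1-ol | OCC#CCCl | starting material
15 | 4-chlorobut-2-ynal | O=CC#CCCl | intermediate
16 | [(2R,3R)-3-[(2Z,6S)-9-chloro-6-hydroxy-4-methylidenenon-2-en-7-yn-1-yl]-3-methyloxiran-2-yl]methanol | ClCC#C[C@@H](O)CC(=C)/C=C\C[C@@]1(C)O[C@@H]1CO | intermediate
17 | (2S,3R)-3-[(2Z,6S)-9-chloro-6-hydroxy-4-methylidenenon-2-en-7-yn-1-yl]-3-methyloxirane-2-carbaldehyde | ClCC#C[C@@H](O)CC(=C)/C=C\C[C@@]1(C)O[C@@H]1C=O | intermediate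
18 | (2S,3R)-3-[(2Z,6S)-6-[(tert-butyldimethylsilyl)oxy]-9-chloro-4-methylidenenon-2-en-7-yn-1-yl]-3-methyloxirane-2-carbaldehyde | ClCC#C[C@@H](O[Si](C)(C)C(C)(C)C)CC(=C)/C=C\C[C@@]1(C)O[C@@H]1C=O | intermediate
19 | (1Z,4R,5R,6S,8S)-8-[(tert-butyldimethylsilyl)oxy]-4,5-epoxy-7-ethenylidene-4-methyl-10-methylidenecyclodec-1-en-6-ol (macrocyclic α-allenol; C11=C13H2 on C7) | CC(C)(C)[Si](C)(C)O[C@H]1CC(=C)/C=C\C[C@@]2(C)O[C@@H]2[C@@H](O)C1=C=C | intermediate
20 | (1Z,4R,5R,6S,8S)-13-acetoxy-8-[(tert-butyldimethylsilyl)oxy]-4,5-epoxygermacra-1,7(11),10(14)-trien-12,6-olide | CC(C)(C)[Si](C)(C)O[C@H]1CC(=C)/C=C\C[C@@]2(C)O[C@@H]2[C@H]2OC(=O)C(COC(C)=O)=C12 | intermediate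
21 | (1Z,4R,5R,6S,8S)-13-acetoxy-4,5-epoxy-8-hydroxygermacra-1,7(11),10(14)-trien-12,6-olide | O[C@H]1CC(=C)/C=C\C[C@@]2(C)O[C@@H]2[C@H]2OC(=O)C(COC(C)=O)=C12 | intermediate
22 | ethyl 2-(hydroxymethyl)prop-2-enoate | C=C(CO)C(=O)OCC | starting material
23 | ethyl 2-({[tert-butyl(dimethyl)silyl]oxy}methyl)prop-2-enoate | C=C(CO[Si](C)(C)C(C)(C)C)C(=O)OCC | intermediate
24 | 2-({[tert-butyl(dimethyl)silyl]oxy}methyl)prop-2-enoic acid | C=C(CO[Si](C)(C)C(C)(C)C)C(=O)O | intermediate
25 | (1Z,4R,5R,6S,8S)-13-acetoxy-8-{[2-({[tert-butyl(dimethyl)silyl]oxy}methyl)prop-2-enoyl]oxy}-4,5-epoxygermacra-1,7(11),10(14)-trien-12,6-olide | C=C(CO[Si](C)(C)C(C)(C)C)C(=O)O[C@H]1CC(=C)/C=C\C[C@@]2(C)O[C@@H]2[C@H]2OC(=O)C(COC(C)=O)=C12 | intermediate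
26 | (1Z,4R,5R,6S,8S)-13-acetoxy-4,5-epoxy-8-{[2-(hydroxymethyl)prop-2-enoyl]oxy}germacra-1,7(11),10(14)-trien-12,6-olide | C=C(CO)C(=O)O[C@H]1CC(=C)/C=C\C[C@@]2(C)O[C@@H]2[C@H]2OC(=O)C(COC(C)=O)=C12 | intermediate
27 | (1R,2S,4R,5R,6S,8S)-13-acetoxy-1,2:4,5-diepoxy-8-{[2-(hydroxymethyl)prop-2-enoyl]oxy}germacra-7(11),10(14)-dien-12,6-olide | C=C(CO)C(=O)O[C@H]1CC(=C)[C@H]2O[C@H]2C[C@@]2(C)O[C@@H]2[C@H]2OC(=O)C(COC(C)=O)=C12 | target

**Step count and risks**

Total: 17 steps. Longest linear sequence: 15 steps (steps 1–6, 8–13 and 15–17). Steps 7 and 14 make the two side reagents.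

Most likely to fail, first: step 12, the proposed oxidative acetoxy-cyclocarbonylation. It may be diverted by 5-endo oxypalladation of the allenol to a dihydrofuran, by palladium/benzoquinone oxidation of the ring diene, or by β-hydride loss from the π-allyl intermediate. The fallback uses known reactions only; it sets out from allenol 19 and comes back at butenolide 20. Iodoetherification of 19 (I2, NaHCO3, MeCN, 0 °C) gives the 3-iodo-2,5-dihydrofuran F1. Stille coupling of F1 with (tributylstannyl)methanol (Pd(PPh3)4, dioxane, 80 °C) gives the hydroxymethyl dihydrofuran F2, and Ac2O/pyridine gives the acetate F3. Oxidation of the doubly activated ring O–CH2 of F3 (CrO3·3,5-dimethylpyrazole, CH2Cl2, −20 °C) gives 20. In this variant the allene terminus becomes the lactone carbonyl and the stannane supplies the acetoxymethyl carbon, so the constitution and the C6 configuration of 20 are the same; selectivity of the chromium oxidation over the other allylic positions is its weak point.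

Second: step 11, the chromium ring closure. It may give oligomers, the 12-membered homopropargylic alkyne from attack through C13, β-elimination of the C8 silyloxy group, or the C6 epimer. The fallback closes the same C6–C7 bond by alkenylchromium addition instead; it sets out from boronate 13 and comes back at alcohol 21, bypassing steps 9–13. 3,3-Diethoxyprop-1-yne is carboxylated (n-BuLi, ClCO2Me) to methyl 4,4-diethoxybut-2-ynoate F4. Iodide addition with aldol capture of formaldehyde (MgI2, (CH2O)n, CH2Cl2, 0 °C) gives the (Z)-β-iodo-α-(hydroxymethyl) enoate F5, acetylation gives the acetate F6, and aqueous trifluoroacetic acid unmasks the iodo enal F7. Allylboration of F7 with 13 under (S)-TRIP catalysis gives the carbinol F8, and TEMPO/PhI(OAc)2 gives the epoxy aldehyde F9. CrCl2 with NiCl2 (1 mol%) in DMSO/THF at high dilution then adds the alkenylchromium to the C6 aldehyde, and the resulting alkoxide lactonises onto the cis methyl ester to give 21 directly. The C6 outcome of this closure would again have to be checked.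

Third: step 17, the late Shi epoxidation. The macrocycle may override the catalyst and give the 1,2-epimer, or the exocyclic alkene may be over-oxidised. The fallback installs the oxirane by halohydrin formation and closure; it sets out from diene 26 and comes back at target 27. NBS in THF/H2O at 0 °C places bromine on C2 and water on the allylic C1, anti to each other, to give the bromohydrin F10, and Ag2O in THF closes it by SN2 displacement to the cis-epoxide. Because the oxygen ends up on the face opposite to the one attacked by the electrophile, this route is complementary in facial sense to a direct substrate-controlled epoxidation; F10 as drawn is the diastereomer that leads to 27.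

**Further compounds**
F1 | step 12 | 6,13-epoxy-11-iodo analogue of 19 (3-iodo-2,5-dihydrofuran fused at C6–C7, 8-silyl ether) | CC(C)(C)[Si](C)(C)O[C@H]1CC(=C)/C=C\C[C@@]2(C)O[C@@H]2[C@H]2OCC(I)=C12
F2 | step 12 | 3-(hydroxymethyl)-2,5-dihydrofuran analogue of F1 | CC(C)(C)[Si](C)(C)O[C@H]1CC(=C)/C=C\C[C@@]2(C)O[C@@H]2[C@H]2OCC(CO)=C12
F3 | step 12 | 3-(acetoxymethyl)-2,5-dihydrofuran analogue of F1 | CC(C)(C)[Si](C)(C)O[C@H]1CC(=C)/C=C\C[C@@]2(C)O[C@@H]2[C@H]2OCC(COC(C)=O)=C12
F4 | step 11 | methyl 4,4-diethoxybut-2-ynoate | CCOC(OCC)C#CC(=O)OC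
F5 | step 11 | methyl (2Z)-4,4-diethoxy-2-(hydroxymethyl)-3-iodobut-2-enoate | I/C(C(OCC)OCC)=C(/CO)C(=O)OC
F6 | step 11 | methyl (2Z)-2-(acetoxymethyl)-4,4-diethoxy-3-iodobut-2-enoate | I/C(C(OCC)OCC)=C(/COC(C)=O)C(=O)OC
F7 | step 11 | methyl (2Z)-2-(acetoxymethyl)-3-iodo-4-oxobut-2-enoate | I/C(C=O)=C(/COC(C)=O)C(=O)OC
F8 | step 11 | methyl (2Z,4S,8Z)-2-(acetoxymethyl)-4-hydroxy-10-[(2R,3R)-3-(hydroxymethyl)-2-methyloxiran-2-yl]-3-iodo-6-methylidenedeca-2,8-dienoate | COC(=O)/C(COC(C)=O)=C(\I)[C@@H](O)CC(=C)/C=C\C[C@@]1(C)O[C@@H]1CO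
F9 | step 11 | methyl (2Z,4S,8Z)-2-(acetoxymethyl)-10-[(2R,3S)-3-formyl-2-methyloxiran-2-yl]-4-hydroxy-3-iodo-6-methylidenedeca-2,8-dienoate | COC(=O)/C(COC(C)=O)=C(\I)[C@@H](O)CC(=C)/C=C\C[C@@]1(C)O[C@@H]1C=O
F10 | step 17 | (1R,2R)-2-bromo-1-hydroxy-1,2-dihydro derivative of 26 (trans-bromohydrin) | C=C(CO)C(=O)O[C@H]1CC(=C)[C@@H](O)[C@H](Br)C[C@@]2(C)O[C@@H]2[C@H]2OC(=O)C(COC(C)=O)=C12
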